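**Retrosynthetic overview**
- The six-membered triketone ring is made last: one-carbon ring expansion of a cyclopenta[b]pyran-5,6-dione (a 1,2-dione) with 1-diazo-4-methylpentan-2-one, where a 1,2-acyl shift inserts the acyl-bearing carbon between the two carbonyls.
- The C8 prenyl group comes from a Stille coupling on a vinyl bromide; the bromine is put in first, blocks that carbon and keeps a third alkene out of the cyclisation.
- The 2H-pyran and the C4a quaternary stereocentre come from a desymmetrising Wacker-type cyclisation of an achiral gem-diprenyl bromo-enol (new step).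
- The gem-diprenyl unit comes from dianion alkylation of brominated cyclopentane-1,2,4-trione with two equivalents of prenyl bromide.
- Ring order: five-membered carbocycle (bought) → 2H-pyran → carbocycle enlarged from five to six members.

Assumptions: cyclopentane-1,2,4-trione (CAS 15849-14-6) is taken as a catalogue compound; enolisable compounds are drawn as one tautomer; the ligand enantiomer in step 3 is chosen to give the (4aR) product, and the sense is checked in the first run.

**Step 1**
Reactants: 1 cyclopentane-1,2,4-trione
Product: 2 3-bromo-4-hydroxycyclopent-3-ene-1,2-dione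
Conditions: NBS (1.0 equiv), MeCN, 0 °C
Reagents that add atoms: N-bromosuccinimide, O=C1CCC(=O)N1Br
Why: Electrophilic α-bromination of a cyclic β-dicarbonyl enol; the two active methylene positions of 1 are equivalent, so one equivalent of NBS gives a single monobromide, and no stereocentre is formed.

**Step 2**
Reactants: 2 3-bromo-4-hydroxycyclopent-3-ene-1,2-dione; 3 1-bromo-3-methylbut-2-ene (prenyl bromide, first equivalent)
Product: 5 3-bromo-4-hydroxy-5,5-bis(3-methylbut-2-en-1-yl)cyclopent-3-ene-1,2-dione, via monoprenyl bromo-enol 4 (not isolated)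
Conditions: LiN(SiMe3)2 (2.1 equiv), THF, –78 °C; 3 (1.05 equiv), –78 → –20 °C; LiN(SiMe3)2 (1.1 equiv), –78 °C; 3 (second 1.05 equiv), → 0 °C; 1 M HCl work-up
Reagents that add atoms: 1-bromo-3-methylbut-2-ene (compound 3, second equivalent), CC(C)=CCBr
Why: Dianion alkylation of a β-dicarbonyl (two successive SN2 reactions on an allylic bromide, one equivalent of 3 each): once the acidic bromo-enol proton is gone, further base can deprotonate only C5, and this less stabilised carbanion is prenylated first to 4 and then again to 5 while the brominated enolate carbon stays unreactive, giving an achiral product with two enantiotopic prenyl groups.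

**Step 3**
Reactants: 5 3-bromo-4-hydroxy-5,5-bis(3-methylbut-2-en-1-yl)cyclopent-3-ene-1,2-dione
Product: 6 (4aR)-7-bromo-2,2-dimethyl-4a-(3-methylbut-2-en-1-yl)cyclopenta[b]pyran-5,6(2H,4aH)-dione
Conditions: Pd(OCOCF3)2 (10 mol %), i-Pr-SPRIX (spiro bis(isoxazoline) ligand, 12 mol %, the enantiomer that gives the 4aR dione), p-benzoquinone (2 equiv), CH2Cl2, 25 °C
Reagents that add atoms: none
Why: Proposed new method: enantiotopic-group-selective Wacker-type cyclisation, in which the ligand-bound divalent palladium activates one of the two enantiotopic prenyl alkenes, the C4 enol oxygen (the only enolisable oxygen next to the quaternary carbon, because the neighbouring 1,2-dione carbonyl cannot enolise) adds 6-endo to the dimethyl-substituted alkene carbon through a chair-like transition state, and β-hydride elimination, possible only towards the ring CH2, gives the 2H-pyran and fixes C4a as R while the second prenyl group has no hydroxyl left to react with; the closest known reaction types are the enantioselective Pd–SPRIX 6-endo Wacker-type cyclisation of 2-alkenyl-1,3-diketones and the oxidative cyclisation of ortho-prenylphenols to 2,2-dimethylchromenes, neither of which has been used to tell apart two prenyl groups on one carbon.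

**Step 4**
Reactants: 3 1-bromo-3-methylbut-2-ene (prenyl bromide)
Product: 7 tributyl(3-methylbut-2-en-1-yl)stannane
Conditions: Bu3SnH, LiN(iPr)2, THF, 0 °C; then 3, –78 °C → rt
Reagents that add atoms: tributyltin hydride, CCCC[SnH](CCCC)CCCC
Why: Stannyl-anion alkylation: SN2 displacement of the primary allylic bromide by tributylstannyllithium gives the linear prenylstannane.

**Step 5**
Reactants: 6 (4aR)-7-bromo-2,2-dimethyl-4a-(3-methylbut-2-en-1-yl)cyclopenta[b]pyran-5,6(2H,4aH)-dione; 7 tributyl(3-methylbut-2-en-1-yl)stannane
Product: 8 (4aR)-2,2-dimethyl-4a,7-bis(3-methylbut-2-en-1-yl)cyclopenta[b]pyran-5,6(2H,4aH)-dione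
Conditions: Pd2(dba)3 (2.5 mol %), AsPh3 (10 mol %), DMF, 50 °C
Reagents that add atoms: none
Why: Stille cross-coupling of an electron-poor α-bromo enone under neutral conditions; reductive elimination from the less hindered primary allylpalladium end gives the linear prenyl group, and the 1,2-dione, the pyran and the C4a stereocentre are not touched.

**Step 6**
Reactants: 9 3-methylbutanoyl chloride
Product: 10 1-diazo-4-methylpentan-2-one
Conditions: CH2N2 (2.2 equiv), Et2O, 0 °C → rt
Reagents that add atoms: diazomethane, C=[N+]=[N-]
Why: Acylation of diazomethane by an acid chloride (first stage of the Arndt–Eistert sequence), the second equivalent of diazomethane taking up HCl as chloromethane; no stereocentre.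

**Step 7**
Reactants: 8 (4aR)-2,2-dimethyl-4a,7-bis(3-methylbut-2-en-1-yl)cyclopenta[b]pyran-5,6(2H,4aH)-dione; 10 1-diazo-4-methylpentan-2-one
Product: 11 (4aR)-7-hydroxy-2,2-dimethyl-6-(3-methylbutanoyl)-4a,8-bis(3-methylbut-2-en-1-yl)-2H-chromen-5(4aH)-one
Conditions: Sc(OTf)3 (10 mol %), CH2Cl2, –40 → 0 °C; pH 7 buffer work-up
Reagents that add atoms: none
Why: Lewis-acid-catalysed diazo–carbonyl homologation (Büchner–Curtius–Schlotterbeck reaction, a Tiffeneau–Demjanov-type ring expansion): the diazo carbon of 10 adds to one carbonyl of the scandium-activated 1,2-dione and the neighbouring carbonyl carbon makes a 1,2-acyl shift with loss of N2, which places CH(COCH2CHMe2) between C5 and C6 whichever carbonyl is attacked, and enolisation gives the triketone with the C4a stereocentre (R) untouched.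

**Compound list**
1 | cyclopentane-1,2,4-trione | O=C1CC(=O)C(=O)C1 | starting material
2 | 3-bromo-4-hydroxycyclopent-3-ene-1,2-dione | O=C1CC(O)=C(Br)C1=O | intermediate
3 | 1-bromo-3-methylbut-2-ene (prenyl bromide) | CC(C)=CCBr | starting material
4 | 3-bromo-4-hydroxy-5-(3-methylbut-2-en-1-yl)cyclopent-3-ene-1,2-dione | O=C1C(CC=C(C)C)C(O)=C(Br)C1=O | intermediate
5 | 3-bromo-4-hydroxy-5,5-bis(3-methylbut-2-en-1-yl)cyclopent-3-ene-1,2-dione | O=C1C(CC=C(C)C)(CC=C(C)C)C(O)=C(Br)C1=O | intermediate
6 | (4aR)-7-bromo-2,2-dimethyl-4a-(3-methylbut-2-en-1-yl)cyclopenta[b]pyran-5,6(2H,4aH)-dione | BrC1=C2OC(C)(C)C=C[C@@]2(CC=C(C)C)C(=O)C1=O | intermediate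
7 | tributyl(3-methylbut-2-en-1-yl)stannane | CC(C)=CC[Sn](CCCC)(CCCC)CCCC | intermediate
8 | (4aR)-2,2-dimethyl-4a,7-bis(3-methylbut-2-en-1-yl)cyclopenta[b]pyran-5,6(2H,4aH)-dione | CC(C)=CCC1=C2OC(C)(C)C=C[C@@]2(CC=C(C)C)C(=O)C1=O | intermediate
9 | 3-methylbutanoyl chloride | CC(C)CC(Cl)=O | starting material
10 | 1-diazo-4-methylpentan-2-one | CC(C)CC(=O)C=[N+]=[N-] | intermediate
11 | (4aR)-7-hydroxy-2,2-dimethyl-6-(3-methylbutanoyl)-4a,8-bis(3-methylbut-2-en-1-yl)-2H-chromen-5(4aH)-one | CC(C)=CCC1=C2OC(C)(C)C=C[C@@]2(CC=C(C)C)C(=O)C(C(=O)CC(C)C)=C1O | target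

**Step count**
Total steps: 7 (steps 4 and 6 are side branches). Longest linear sequence: 5 (steps 1, 2, 3, 5, 7).

**Steps most likely to fail**

Step 3 (the proposed new method). The catalyst may give low enantioselectivity, some 5-exo closure, or slow turnover with the weakly nucleophilic bromo-enol. The fallback sets out from 5 and comes back at 6, using known selenium chemistry and resolution. Compound 5 is cyclised with N-(phenylseleno)phthalimide and catalytic camphorsulfonic acid in CH2Cl2 (6-endo selenoetherification) to the racemic selenide F1. Oxidation with mCPBA at –78 °C and warming with iPr2NH eliminates the selenoxide towards the ring CH2 and gives the racemic bromo-dione F2. Preparative chiral SFC then delivers 6 and the unwanted (4aS) enantiomer F3, at the cost of half the material.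

Step 7. The quaternary C4a or the alkenyl C7 could migrate instead of the acyl carbon. The Lewis acid may also ionise the tertiary allylic ether, or be sequestered by the chelating triketone product. The fallback sets out from 8 (together with 10) and comes back at 11 by a stepwise, acid-free sequence. DBU-catalysed aldol-type addition of 10 to the 1,2-dione in MeCN at 0 °C gives the α-diazo-β-hydroxy ketone F4. Rh2(OAc)4 (1 mol %) in CH2Cl2 at 25 °C then forms the metal carbene, which rearranges by 1,2-acyl shift with loss of N2 to 11.

Step 5. The allylstannane could add to the reactive 1,2-dione, or some reverse-prenyl product could form. The fallback sets out from 6 and comes back at 11 by inverting the order of events. Compound 6 is first ring-expanded with 10 under the step 7 conditions to the bromo-triketone F5, in which no free ketone remains. Stille coupling of F5 with 7 (Pd2(dba)3, AsPh3, DMF, 50 °C) is then the last step.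

**Further compounds**
F1 | step 3 | 7-bromo-2,2-dimethyl-4a-(3-methylbut-2-en-1-yl)-3-(phenylselanyl)-3,4-dihydrocyclopenta[b]pyran-5,6(2H,4aH)-dione (racemic, diastereomer mixture) | BrC1=C2OC(C)(C)C([Se]c3ccccc3)CC2(CC=C(C)C)C(=O)C1=O
F2 | step 3 | racemic 7-bromo-2,2-dimethyl-4a-(3-methylbut-2-en-1-yl)cyclopenta[b]pyran-5,6(2H,4aH)-dione | BrC1=C2OC(C)(C)C=CC2(CC=C(C)C)C(=O)C1=O
F3 | step 3 | (4aS)-7-bromo-2,2-dimethyl-4a-(3-methylbut-2-en-1-yl)cyclopenta[b]pyran-5,6(2H,4aH)-dione | BrC1=C2OC(C)(C)C=C[C@]2(CC=C(C)C)C(=O)C1=O
F4 | step 7 | 5-(1-diazo-4-methyl-2-oxopentyl)-5-hydroxy-2,2-dimethyl-4a,7-bis(3-methylbut-2-en-1-yl)-4a,5-dihydrocyclopenta[b]pyran-6(2H)-one (C4a as in 8, both C5 epimers) | CC(C)=CCC1=C2OC(C)(C)C=C[C@@]2(CC=C(C)C)C(O)(C(=[N+]=[N-])C(=O)CC(C)C)C1=O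
F5 | step 5 | (4aR)-8-bromo-7-hydroxy-2,2-dimethyl-6-(3-methylbutanoyl)-4a-(3-methylbut-2-en-1-yl)-2H-chromen-5(4aH)-one | BrC1=C2OC(C)(C)C=C[C@@]2(CC=C(C)C)C(=O)C(C(=O)CC(C)C)=C1O
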